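At early times, while partner is still being fed, alder's readings lie within the scatter of zero, so ask of both runs how much product appears per unit of partner concentration integrated over time.

the same everywhere: protic impurity 0.125 M; free catalyst 10 mol%
- alder: starting material 0.031 M; partner 1.2 equiv (fed, over 20 s); temperature −28 °C; run made earlier; the fed solution adds 0.10 times the starting volume
- maple: starting material 0.18 M; partner 1.2 equiv (fed, over 20 s); temperature 0 °C; run made earlier; the fed solution adds 0.10 times the starting volume
- teal: starting material 0.25 M; partner 1.20 equiv (fed, over 20 s); at −40 °C until 20 s, from then on at 10 °C; the fed solution adds 0.10 times the starting volume; time 4.0 min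
- blue: starting material 0.060 M; partner 1.20 equiv (fed, over 20 s); at −40 °C throughout; the fed solution adds 0.10 times the starting volume; time 4.0 min

| run | time / s | product / % |
|---|---|---|
| alder | 10.0 | 0.4 |
| alder | 12.0 | 0 |
| alder | 30.0 | 3.1 |
| alder | 60.0 | 8.8 |
| maple | 10.0 | 13.5 |
| maple | 15.0 | 25.8 |

(readings scatter by 0.5 percentage points)

- the flask that ends with the higher amount of product, in percent of the starting material charged, or "neither" when 2 percentage points or less lies between them (teal / blue / neither)
- final product, as a percentage of the starting material charged, in teal
- final product, as a percentage of the starting material charged, in blue

- charges are per starting volume, the dose included; the dosed solution carries all of it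
- a reading or a percentage of product counts all its forms, free or not
- where the amount of starting material changes, what is given in equivalents or mol% on it follows

Dividing a reading by the partner integral behind it gives 0.0473 /M/s for alder at 60.0 s and 0.250 /M/s for maple at 10.0 s. If the rate is first order in catalyst and in partner, the concentration drops out at a fixed 10 mol%, and the feed's dilution cancels. The two readings then stand 0.723 powers of ten apart between −28 °C and 0 °C. A straight line of the logarithm against temperature, drawn through these two readings, gives 0.0232 /M/s at −40 °C and 0.453 /M/s at 10 °C.

Blue then has a reach of 0.384, the yield per partner integral times the partner integral on offer by the end. This is a Damköhler number, counting e-foldings of starting material with partner held at its charge. Teal's reach is 30.0. My reckoning reads blue as 31.9 % and teal as >99.9 %.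

One number is not enough: alder and maple both carried 0.125 M of protic impurity, so their readings do not show what a change in it does, and it stands at 0.500 equivalents to starting material in teal and 2.08 in blue. If it took starting material to its full charge, teal would keep 50.0 %. So I commit to teal between that and full conversion, and to teal as the richer flask.

The forecast says teal, with teal 78 % and blue 25 %: “Partner competes with impurity, with a floor near 70% if the impurity is fully consumed, so about 78%.” My floor lies lower than its 70%, and its blue lies below mine.

The flask gives teal, with teal 60.9 % and blue 24.4 %.

    starting material + free catalyst → catalyst intermediate A (k = 1.85 /M/s, Ea = 46.0 kJ/mol)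
    catalyst intermediate A ⇌ catalyst intermediate B (K = 1.80, k = 0.457 /s, Ea = 55.0 kJ/mol, ΔH = −18.0 kJ/mol)
    partner + catalyst intermediate B ⇌ catalyst intermediate C (K = 49.0 /M, k = 0.471 /M/s, Ea = 44.0 kJ/mol, ΔH = −54.0 kJ/mol)
    catalyst intermediate C → free catalyst + product (k = 0.386 /s, Ea = 64.0 kJ/mol)
    starting material + protic impurity → quenched substrate (k = 0.0701 /M/s, Ea = 42.0 kJ/mol)
    crystals ⇌ product, rate k6*(cs6 - [product]) while solid is left; crystals form when [product] > cs6 (solubility = 0.220 M, k = 2.42 /s)
    (constants at −40 °C)

Blue's reach of 0.384 reckoned a product that the flask reached 0.765 of. A flask like blue at 0.10 M of starting material, with the equivalents and loadings held, has reach 0.640, and its 36.6 % is 0.774 of the reckoned 47.3 %. In blue at 4.00 min, the half-life of starting material is 2.2 min by the step with free catalyst and 2.1 min by the step with protic impurity. At that time blue holds 24.4 % product against 61.3 % quenched substrate.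

All runs were generated by integration from invented constants; noise was put on by code.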